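The numbers in the tables were generated by integration for an exercise, noise included.

If a catalyst meets an impurity that removes it one for one, the winter flask turns on which charge is the larger, and the reckoning need follow the small difference between them.

| setting | winter | dawn | flask |
|---|---|---|---|
| substrate | 0.11 M | 0.11 M | 0.11 M |
| gas phase | 4.3 mM (held) | 4.3 mM (held) | 4.3 mM (held) |
| free catalyst | 55 µM | 55 µM | 55 µM |
| impurity | 64 µM | 130 µM | 64 µM |
| remark | the very flask that is asked about, followed so far | run made earlier |  |
| time |  |  | 10 d |

winter run (percent of the substrate charged)

| time / h | product / % | substrate / % |
|---|---|---|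
| 8.00 | 7.8 | 89.2 |
| 15.0 | 9.4 | 84.5 |
| 20.0 | 9.4 | 82.0 |
| 30.0 | 9.6 | 79.1 |
| 40.0 | 9.7 | 75.9 |

dawn run (percent of the substrate charged)

| time / d | product / % | substrate / % |
|---|---|---|
| 0.625 | 2.0 | 90.6 |
| 1.25 | 2.2 | 85.3 |
| 2.08 | 1.6 | 80.0 |
| 2.50 | 2.4 | 77.7 |
| 3.00 | 2.1 | 75.3 |
| 4.00 | 1.8 | 72.2 |

(readings scatter by 0.5 percentage points)

- at the start none of the gas phase is in solution

- east: doubling the transfer coefficient of the gas phase, all else as stated
- north-west: doubling the saturation concentration of gas phase, all else as stated
- north-east: doubling the amount of free catalyst, all else as stated

* how much product there is at 10 d, in percent of the substrate charged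
* the change that raises the amount of product at 10 d, in percent of the substrate charged most ("none" if none brings more than 2 percentage points) (east / north-west / north-east / none)
* amount of product at 10 d, in percent of the substrate charged, after north-east

The readings form a ladder of two rungs. On the faster rung, product in the winter run reads 7.8% at 8.00 h and 9.7% at 40.0 h, whereas the dawn run, with about twice the impurity, ends at 1.8%, so the working catalyst appears to be lost within hours. On the slower rung, substrate in the dawn run keeps falling to 72.2% at 4.00 d while product stays flat, which marks a side drain of days that makes no product.

Against that background the small difference is worth computing: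

impurity margin = (impurity − catalyst) / impurity = 14.1%

This impurity margin, the fraction of the impurity charge in excess of the catalyst charge, is positive in the winter flask, which makes catalyst the limiting reagent of its own poisoning. The winter flask should therefore stay on its plateau, read as the mean from 20.0 h onward:

plateau = 9.57%

Doubling the catalyst reverses the sign of the margin and should leave 41.8% of the doubled charge working. Scaling the plateau by catalyst and time, with 15.0 h as the old working time, gives:

reckoned product = 128%

That exceeds the charge, so it stands as a sign of high conversion and not as an amount, and this reckoning chooses north-east, since the other changes leave the margin as it stands.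

The forecast gives 9.7% (9.2% to 10.4%), a little above the plateau reckoned here, and chooses north-east because the doubled catalyst “outlasts the impurity”, with 96% (82% to 99.5%).

The winter flask gives 10.0% at 10 d; the best change is north-east, with 97.4%.

    gas phase ⇌ dissolved gas, rate k1*(csat - [dissolved gas]) (kL = 0.0400 min⁻¹)
    substrate + dissolved gas + free catalyst → free catalyst + product (k = 3800 L² mol⁻² min⁻¹)
    free catalyst + impurity → spent catalyst (k = 230 L mol⁻¹ min⁻¹)
    substrate ⇌ dormant form (K = 0.560, k = 8.60 × 10⁻⁵ min⁻¹)

The winter flask ends with 0% free catalyst and 14% of its impurity, the margin of 14.1% over again. Poisoning is the main reason for the stall: without that step the winter flask gives 97.9% instead of 10.0%. In the neighbour flask charged with 9.3 × 10⁻⁵ M of free catalyst, the same subtraction predicts that 31.2% of the catalyst survives, and that flask ends with 31.2% free catalyst and 95.3% product.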